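The route rests on cutting the C2'–C3' bond of the side chain on ring carbon C6 of the benzoquinone ring. C1'–C9' is an unbranched methylene run, so C3'–C15', with the Z-configured C10'=C11' alkene, is exactly myristoleic acid less its carboxyl carbon. A mixed Kolbe electrolysis joins this thirteen-carbon primary radical to the two-carbon radical from a quinone propanoic acid in one operation, forming one C(sp3)–C(sp3) bond with no ring closure and no new stereocentre. The precursor is the fully substituted 2,5-dimethoxy-3-methyl-1,4-benzoquinone bearing a 2-carboxyethyl group on C6, made in five steps from 1,2,4,5-tetramethoxybenzene. Basic hydrolysis of the two methoxy groups then gives the target.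

Key step: step 6

Remark: the target is drawn as one tautomer of the 2,5-dihydroxy-1,4-benzoquinone and is treated as that tautomeric pair. Atom count for the coupling: the quinone acid supplies C1'–C2', C2–C14 of myristoleic acid supply C3'–C15', and its C9=C10 Z alkene becomes C10'=C11'. All structures below agree with this count.

Step 1
Reactants: 1 1,2,4,5-tetramethoxybenzene
Product: 3 1,2,4,5-tetramethoxy-3-methylbenzene, via (2,3,5,6-tetramethoxyphenyl)lithium 2 (not isolated)
Conditions: n-BuLi (1.05 equiv), TMEDA, THF, 0 °C to rt; MeI, 0 °C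
Reagents that add atoms: iodomethane, CI
Why: Directed ortho-metalation removes a ring hydrogen flanked by two methoxy groups, and the aryllithium is methylated by SN2 attack on iodomethane.

Step 2
Reactants: 3 1,2,4,5-tetramethoxy-3-methylbenzene
Product: 6 2,3,5,6-tetramethoxy-4-methylbenzaldehyde, via (2,3,5,6-tetramethoxy-4-methylphenyl)lithium 4 (not isolated), via lithium hemiaminal alkoxide 5 (not isolated)
Conditions: n-BuLi (1.1 equiv), TMEDA, THF, 0 °C to rt; DMF, 0 °C; H2O
Reagents that add atoms: N,N-dimethylformamide, CN(C)C=O
Why: The one remaining ring hydrogen, again between two methoxy groups, is lithiated by directed ortho-metalation and the aryllithium is formylated with DMF (Bouveault aldehyde synthesis), the tetrahedral adduct collapsing to the aldehyde on aqueous quench.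

Step 3
Reactants: 6 2,3,5,6-tetramethoxy-4-methylbenzaldehyde; 7 malonic acid
Product: 9 (E)-3-(2,3,5,6-tetramethoxy-4-methylphenyl)prop-2-enoic acid, via arylidenemalonic acid 8 (not isolated)
Conditions: pyridine, piperidine (cat.), 90 to 115 °C; aq. HCl
Reagents that add atoms: none
Why: Knoevenagel–Doebner condensation gives the arylidenemalonic acid, which decarboxylates in hot pyridine to the thermodynamically preferred E cinnamic acid, whose alkene geometry is removed again in step 4.

Step 4
Reactants: 9 (E)-3-(2,3,5,6-tetramethoxy-4-methylphenyl)prop-2-enoic acid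
Product: 10 3-(2,3,5,6-tetramethoxy-4-methylphenyl)propanoic acid
Conditions: H2 (1 atm), 10% Pd/C, EtOAc, rt
Reagents that add atoms: none
Why: Heterogeneous catalytic hydrogenation saturates the conjugated C=C bond, while the hexasubstituted arene, the methyl ethers and the carboxylic acid are inert under these conditions.

Step 5
Reactants: 10 3-(2,3,5,6-tetramethoxy-4-methylphenyl)propanoic acid
Product: 11 3-(2,5-dimethoxy-4-methyl-3,6-dioxocyclohexa-1,4-dien-1-yl)propanoic acid
Conditions: (NH4)2Ce(NO3)6 (2.5 equiv), MeCN/H2O (2:1), 0 °C
Reagents that add atoms: water, O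
Why: Tetravalent cerium oxidises the electron-rich arene to its radical cation, water adds at a methoxy-bearing carbon and methanol is lost twice (oxidative demethylation of a para-dimethoxyarene), either para pair of methoxy groups giving the same 2,5-dimethoxy-1,4-benzoquinone while the saturated acid chain is inert.

Step 6
Reactants: 11 3-(2,5-dimethoxy-4-methyl-3,6-dioxocyclohexa-1,4-dien-1-yl)propanoic acid; 12 myristoleic acid, (Z)-tetradec-9-enoic acid (4 equiv)
Product: 13 2,5-dimethoxy-3-methyl-6-[(Z)-pentadec-10-enyl]-1,4-benzoquinone
Conditions: Pt anode, Pt cathode, divided cell (glass frit), MeOH, NaOMe (0.1 equiv per CO2H), catholyte NaOMe/MeOH, constant current ca. 0.25 A cm−2, 15 °C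
Reagents that add atoms: none
Why: Proposed new method: each carboxylate is discharged at the platinum anode to an acyloxy radical that loses CO2 at once, and the resulting 2-(quinonyl)ethyl and (Z)-tridec-8-enyl primary radicals, kept at high concentration in the anode layer by the high current density, pair to form the C2'–C3' bond (mixed Kolbe coupling). The closest known reaction type is the mixed Kolbe electrolysis of a Z-alkenoic acid such as oleic acid with a second aliphatic acid, which leaves a remote cis alkene intact; a quinone-bearing acid has not been shown in it. No ring is closed and no stereocentre is made; the only stereo-element, the Z alkene, is separated from the radical carbon by six methylenes, so neither cyclisation nor an allylic radical or cation can scramble it. The selectivity needed is radical pairing over radical addition to the quinone and over reduction of the quinone at the cathode: every ring carbon is substituted, the only intramolecular path of the quinonylethyl radical is a disfavoured 5-endo attack on a carbonyl oxygen, and the frit keeps 11 out of the cathode compartment. The ring is carried as the quinone because it cannot be oxidised further at the anode, whereas the tetramethoxyarene 10 would be oxidised before its carboxylate. Cross- against homo-coupling is only statistical, so 12 is used in excess and the non-polar C26 diene and the polar bis-quinone dimer should be removable by chromatography.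

Step 7
Reactants: 13 2,5-dimethoxy-3-methyl-6-[(Z)-pentadec-10-enyl]-1,4-benzoquinone
Product: 15 2,5-dihydroxy-3-methyl-6-[(Z)-pentadec-10-enyl]-1,4-benzoquinone, via disodium dioxidoquinone salt 14 (not isolated)
Conditions: 2 M NaOH aq., EtOH, N2, 60 °C; then 2 M HCl, 0 °C
Reagents that add atoms: sodium hydroxide, [Na+].[OH-]
Why: Each methoxy group is a vinylogous methyl ester, so hydroxide adds at the methoxy-bearing ring carbon and expels methoxide (addition–elimination, the standard hydrolysis of 2,5-dimethoxy-3,6-dialkyl-1,4-benzoquinones), the dianion formed resists further attack, the isolated Z alkene is untouched by aqueous base, and acidification liberates the target.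

Compound list
1 | 1,2,4,5-tetramethoxybenzene | COc1cc(OC)c(OC)cc1OC | starting material
2 | (2,3,5,6-tetramethoxyphenyl)lithium | [Li]c1c(OC)c(OC)cc(OC)c1OC | intermediate (not isolated)
3 | 1,2,4,5-tetramethoxy-3-methylbenzene | Cc1c(OC)c(OC)cc(OC)c1OC | intermediate
4 | (2,3,5,6-tetramethoxy-4-methylphenyl)lithium | [Li]c1c(OC)c(OC)c(C)c(OC)c1OC | intermediate (not isolated)
5 | lithium (dimethylamino)(2,3,5,6-tetramethoxy-4-methylphenyl)methanolate (racemic) | [Li+].[O-]C(N(C)C)c1c(OC)c(OC)c(C)c(OC)c1OC | intermediate (not isolated)
6 | 2,3,5,6-tetramethoxy-4-methylbenzaldehyde | O=Cc1c(OC)c(OC)c(C)c(OC)c1OC | intermediate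
7 | malonic acid | OC(=O)CC(=O)O | starting material
8 | 2-[(2,3,5,6-tetramethoxy-4-methylphenyl)methylidene]propanedioic acid | OC(=O)C(=Cc1c(OC)c(OC)c(C)c(OC)c1OC)C(=O)O | intermediate (not isolated)
9 | (E)-3-(2,3,5,6-tetramethoxy-4-methylphenyl)prop-2-enoic acid | OC(=O)/C=C/c1c(OC)c(OC)c(C)c(OC)c1OC | intermediate
10 | 3-(2,3,5,6-tetramethoxy-4-methylphenyl)propanoic acid | OC(=O)CCc1c(OC)c(OC)c(C)c(OC)c1OC | intermediate
11 | 3-(2,5-dimethoxy-4-methyl-3,6-dioxocyclohexa-1,4-dien-1-yl)propanoic acid | OC(=O)CCC1=C(OC)C(=O)C(C)=C(OC)C1=O | intermediate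
12 | myristoleic acid, (Z)-tetradec-9-enoic acid | CCCC/C=C\CCCCCCCC(=O)O | starting material
13 | 2,5-dimethoxy-3-methyl-6-[(Z)-pentadec-10-enyl]-1,4-benzoquinone | CCCC/C=C\CCCCCCCCCC1=C(OC)C(=O)C(C)=C(OC)C1=O | intermediate
14 | disodium 3-methyl-6-[(Z)-pentadec-10-enyl]-1,4-benzoquinone-2,5-diolate | CCCC/C=C\CCCCCCCCCC1=C([O-])C(=O)C(C)=C([O-])C1=O.[Na+].[Na+] | intermediate (not isolated)
15 | 2,5-dihydroxy-3-methyl-6-[(Z)-pentadec-10-enyl]-1,4-benzoquinone | CCCC/C=C\CCCCCCCCCC1=C(O)C(=O)C(C)=C(O)C1=O | target

Total step count: 7. Longest linear sequence: 7 steps (1 to 15); myristoleic acid 12 enters at step 6.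

Steps most likely to fail

Step 6 (Proposed new method). The alkyl radicals may add to the quinone ring carbons or carbonyl oxygens, or abstract hydrogen, faster than they pair, and the anode may foul, so that cross-coupling is lost. The fallback uses known chemistry and runs from 3 to 13.
- Hex-1-yne (CCCCC#C) is deprotonated with n-BuLi in THF to hex-1-ynyllithium F1.
- F1 is alkylated with an excess of 1,9-dibromononane (BrCCCCCCCCCBr) in THF/DMPU to 15-bromopentadec-5-yne F2.
- Semi-hydrogenation (H2, Pd/CaCO3 poisoned with Pb(OAc)2, quinoline, hexane) should give (Z)-15-bromopentadec-5-ene F3.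
- Compound 3 is lithiated to 4 as in step 2 and alkylated with F3 (THF/DMPU, 0 °C to rt) to 1,2,4,5-tetramethoxy-3-methyl-6-[(Z)-pentadec-10-enyl]benzene F4.
- Oxidation of F4 with (NH4)2Ce(NO3)6 in MeCN/H2O as in step 5 returns to the route at 13.

Step 5. The neighbouring free carboxyl group may capture the arene radical cation (lactonisation), over-oxidation may set in, and the polar quinone acid may be lost during aqueous work-up. The fallback runs from 10 to 11 with the acid masked.
- 10 is converted with Boc2O, DMAP (cat.) and t-BuOH into tert-butyl 3-(2,3,5,6-tetramethoxy-4-methylphenyl)propanoate F5.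
- F5 is oxidised with (NH4)2Ce(NO3)6 in MeCN/H2O at 0 °C to tert-butyl 3-(2,5-dimethoxy-4-methyl-3,6-dioxocyclohexa-1,4-dien-1-yl)propanoate F6.
- The ester is cleaved with CF3CO2H in CH2Cl2 at rt, conditions that leave the methoxyquinone intact, to rejoin the route at 11.

Step 7. The second methoxy group may hydrolyse sluggishly once the first has given an electron-rich anion, and prolonged heating in alkali may bring ring degradation by oxidative cleavage or contraction. The fallback runs from 13 to 15 and removes the methyl groups at the hydroquinone level.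
- 13 is reduced with Na2S2O4 (EtOAc/H2O, rt) to 2,5-dimethoxy-3-methyl-6-[(Z)-pentadec-10-enyl]benzene-1,4-diol F7.
- F7 is demethylated with BBr3 in CH2Cl2 at −78 to 0 °C, cold enough to spare the isolated alkene, to 3-methyl-6-[(Z)-pentadec-10-enyl]benzene-1,2,4,5-tetrol F8.
- Stirring F8 in EtOAc over aqueous phosphate buffer under air lets it autoxidise to the target 15.

Further compounds
F1 | step 6 | hex-1-ynyllithium | [Li]C#CCCCC
F2 | step 6 | 15-bromopentadec-5-yne | CCCCC#CCCCCCCCCCBr
F3 | step 6 | (Z)-15-bromopentadec-5-ene | CCCC/C=C\CCCCCCCCCBr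
F4 | step 6 | 1,2,4,5-tetramethoxy-3-methyl-6-[(Z)-pentadec-10-enyl]benzene | CCCC/C=C\CCCCCCCCCc1c(OC)c(OC)c(C)c(OC)c1OC
F5 | step 5 | tert-butyl 3-(2,3,5,6-tetramethoxy-4-methylphenyl)propanoate | CC(C)(C)OC(=O)CCc1c(OC)c(OC)c(C)c(OC)c1OC
F6 | step 5 | tert-butyl 3-(2,5-dimethoxy-4-methyl-3,6-dioxocyclohexa-1,4-dien-1-yl)propanoate | CC(C)(C)OC(=O)CCC1=C(OC)C(=O)C(C)=C(OC)C1=O
F7 | step 7 | 2,5-dimethoxy-3-methyl-6-[(Z)-pentadec-10-enyl]benzene-1,4-diol | CCCC/C=C\CCCCCCCCCc1c(OC)c(O)c(C)c(OC)c1O
F8 | step 7 | 3-methyl-6-[(Z)-pentadec-10-enyl]benzene-1,2,4,5-tetrol | CCCC/C=C\CCCCCCCCCc1c(O)c(O)c(C)c(O)c1O
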